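**Plan**

- Retrosynthesis: the 18 phenols are masked as benzyl ethers. Both interflavan bonds, C4(top)–C8(middle) and C4(middle)–C8(bottom), are cut as flavan-4-yl cation/arene pairs. The C-ring of the middle unit is then cut at O1–C8a and C2–C3, which excises 3,4-bis(benzyloxy)benzaldehyde.
- Enabling feature: in the middle unit, C4 (the later cationic interflavan carbon) is bonded to C3 and to A-ring carbon C4a, ortho to C8a. Held as a C4 ketone (dihydroflavonol level, as in the biosynthetic extension-unit precursor), it acidifies C3–H and activates a C8a–F bond. One enolate/aldehyde event (aldol, then SNAr) therefore closes the pyran ring from an acyclic α-alkoxy 2-fluoroaryl ketone.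
- Forward order: A-ring fluoroketone → middle C-ring (key step) → C4=O reduced and converted to a 2-ethoxyethoxy leaving group → C3 ketone → cis-alcohol 15. Compound 15 is the top-unit electrophile as such and the middle-unit electrophile after galloylation. The bottom unit 20 is made from (−)-epicatechin by benzylation and galloylation. Then C4(middle)–C8(bottom), C4(top)–C8(middle), and hydrogenolysis.
- Stereochemistry: C2/C3 from the key step are racemic and are re-set on purpose. C3 passes through the flavan-3-one, and C2/C3 (2R,3R, cis) are fixed by asymmetric hydrogenation with dynamic kinetic resolution. Both C4 centres (4β) come from attack anti to the C3 substituent and 2-aryl group in the cation couplings. The bottom unit comes from the chiral pool.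

Key step: step 5

Remark: 11–14 are racemic, and C4 of 12–15 and 17 and the acetal carbon of the 1-ethoxyethyl group are epimer mixtures; such centres carry no descriptor in the SMILES and the relative configuration is given in the name.

**Route**

Step 1
Reactants: 1 1,3,5-trifluorobenzene
Product: 2 1,3-bis(benzyloxy)-5-fluorobenzene
Conditions: BnOH (2.1 equiv), NaH (2.2 equiv), NMP, 0 → 100 °C
Reagents that add atoms: benzyl alcohol, OCc1ccccc1
Why: Twofold SNAr by sodium benzyl oxide on the fluorine-activated ring should stop after the second substitution because each alkoxy group introduced deactivates the remaining C–F bond.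

Step 2
Reactants: 3 ethyl glycolate
Product: 4 ethyl 2-(1-ethoxyethoxy)acetate
Conditions: ethyl vinyl ether, PPTS (cat.), CH2Cl2, 0 → 23 °C
Reagents that add atoms: ethyl vinyl ether, C=COCC
Why: Acid-catalysed addition of the alcohol to the enol ether (acetal protection) gives a base-stable 1-ethoxyethyl ether that later keeps O3 from competing with O1 in the ring closure.

Step 3
Reactants: 4 ethyl 2-(1-ethoxyethoxy)acetate
Product: 5 2-(1-ethoxyethoxy)-N-methoxy-N-methylacetamide
Conditions: MeNH(OMe)·HCl, i-PrMgCl, THF, −20 → 0 °C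
Reagents that add atoms: N,O-dimethylhydroxylamine hydrochloride, CNOC.Cl
Why: Aminolysis of the ester by the chloromagnesium amide made in situ gives the Weinreb amide, the acetal being inert to the Grignard base.

Step 4
Reactants: 2 1,3-bis(benzyloxy)-5-fluorobenzene, 5 2-(1-ethoxyethoxy)-N-methoxy-N-methylacetamide
Product: 7 1-[2,4-bis(benzyloxy)-6-fluorophenyl]-2-(1-ethoxyethoxy)ethan-1-one, via aryllithium 6 (not isolated)
Conditions: n-BuLi (1.05 equiv), THF, −78 °C; then 5, −78 °C; then H2O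
Reagents that add atoms: none
Why: Directed ortho-lithiation at the C–H flanked by fluorine and benzyloxy, the most acidic position, is followed by Weinreb ketone synthesis, in which the chelated tetrahedral adduct prevents over-addition and −78 °C prevents loss of LiF to a benzyne.

Step 5
Reactants: 7 1-[2,4-bis(benzyloxy)-6-fluorophenyl]-2-(1-ethoxyethoxy)ethan-1-one, 8 3,4-bis(benzyloxy)benzaldehyde
Product: 11 rac-5,7-bis(benzyloxy)-2-[3,4-bis(benzyloxy)phenyl]-3-(1-ethoxyethoxy)chroman-4-one (2,3-trans expected as major isomer), via lithium enolate 9 (not isolated), via lithium aldolate 10 (not isolated)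
Conditions: LiHMDS (1.05 equiv), THF, −78 °C; 8; then DMPU, −78 → 45 °C
Reagents that add atoms: none
Why: LiHMDS removes the C3–H of 7 (acidified by the C4 ketone) to give the chelated Z-enolate 9, which adds to aldehyde 8 through a closed six-membered chair transition state (C2–C3 bond, aldolate 10); on warming with DMPU the C2 alkoxide attacks C8a, ortho to the C4 carbonyl, and fluoride leaves from the carbonyl-stabilised Meisenheimer adduct (O1–C8a bond), precipitation of LiF making the sequence irreversible. The closest known reaction types are the lithium-enolate aldol addition of α-alkoxy aryl ketones and the intramolecular SNAr of β-alkoxides on o-fluoroaryl ketones used for chroman-4-ones, here run in one flask. The pyranone ring closes by addition–elimination at the aromatic carbon C8a, a favoured 6-endo-trig closure because the π-bond that carries the charge to the carbonyl, C8a=C4a, lies inside the new ring. C2 and C3 arise racemic: the Z-enolate should favour the syn (2,3-cis) aldolate, C3 should then equilibrate through the enolate towards the diequatorial 2,3-trans chromanone, and neither centre needs control here because C3 becomes a ketone in step 7 and C2 is re-set in step 8. The step needs closure through O1 and not O3, which the 1-ethoxyethyl acetal on O3 secures; the two benzyloxy groups stand meta to C8a and so do not feed electron density to the carbon attacked, LiHMDS is too weak to metalate the aryl C–H next to fluorine, the aldehyde has no α-hydrogen, and the near-stoichiometric base limits E1cB ring-opening of the product to the chalcone.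

Step 6
Reactants: 11 rac-5,7-bis(benzyloxy)-2-[3,4-bis(benzyloxy)phenyl]-3-(1-ethoxyethoxy)chroman-4-one
Product: 13 rac-(2,3-trans)-5,7-bis(benzyloxy)-2-[3,4-bis(benzyloxy)phenyl]-4-(2-ethoxyethoxy)chroman-3-ol, via flavan-4-ol 12 (not isolated)
Conditions: NaBH4, THF/EtOH, 0 °C, aqueous work-up; crude 12, 2-ethoxyethanol (excess), CSA (cat.), CH2Cl2, 0 → 23 °C
Reagents that add atoms: 2-ethoxyethanol, CCOCCO
Why: Borohydride reduction of the C4 ketone is followed by acid-catalysed SN1 alcoholysis of the very stabilised flavan-4-yl cation, the same acid removing the 1-ethoxyethyl group by transacetalisation; the configuration at C4 is left open because this centre is ionised again in steps 12 and 13.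

Step 7
Reactants: 13 rac-(2,3-trans)-5,7-bis(benzyloxy)-2-[3,4-bis(benzyloxy)phenyl]-4-(2-ethoxyethoxy)chroman-3-ol
Product: 14 rac-5,7-bis(benzyloxy)-2-[3,4-bis(benzyloxy)phenyl]-4-(2-ethoxyethoxy)chroman-3-one
Conditions: Dess–Martin periodinane, pyridine, CH2Cl2, 0 → 23 °C; used without delay
Reagents that add atoms: none
Why: Dess–Martin oxidation of the secondary C3 alcohol under buffered, non-acidic conditions gives the flavan-3-one, which removes the C3 centre and makes C2–H acidic for the next step.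

Step 8
Reactants: 14 rac-5,7-bis(benzyloxy)-2-[3,4-bis(benzyloxy)phenyl]-4-(2-ethoxyethoxy)chroman-3-one
Product: 15 (2R,3R)-5,7-bis(benzyloxy)-2-[3,4-bis(benzyloxy)phenyl]-4-(2-ethoxyethoxy)chroman-3-ol (2,3-cis)
Conditions: H2 (50 atm), RuCl2[(R)-Xyl-SDP][(S,S)-DPEN] (1 mol %; the mirror-image complex if the sense of induction is opposite), KOt-Bu (0.2 equiv), i-PrOH/THF, 23 °C
Reagents that add atoms: none
Why: Noyori-type asymmetric hydrogenation with dynamic kinetic resolution, as established for racemic α-aryl cyclic ketones: base equilibrates C2 through the enolate while the chiral Ru hydride reduces the matched enantiomer from the face anti to the equatorial 2-aryl group, so that catalyst control sets C3 and C2 together as the 2,3-cis (2R,3R) alcohol, C4 remaining an epimer mixture.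

Step 9
Reactants: 15 (2R,3R)-5,7-bis(benzyloxy)-2-[3,4-bis(benzyloxy)phenyl]-4-(2-ethoxyethoxy)chroman-3-ol, 16 3,4,5-tris(benzyloxy)benzoyl chloride
Product: 17 (2R,3R)-5,7-bis(benzyloxy)-2-[3,4-bis(benzyloxy)phenyl]-4-(2-ethoxyethoxy)chroman-3-yl 3,4,5-tris(benzyloxy)benzoate
Conditions: Et3N, DMAP (cat.), CH2Cl2, 0 → 23 °C
Reagents that add atoms: none
Why: DMAP-catalysed acylation of the hindered axial 3-hydroxyl by the acid chloride (nucleophilic catalysis), which touches no stereocentre.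

Step 10
Reactants: 18 (−)-epicatechin
Product: 19 5,7,3',4'-tetra-O-benzyl-(−)-epicatechin [(2R,3R)-5,7-bis(benzyloxy)-2-[3,4-bis(benzyloxy)phenyl]chroman-3-ol]
Conditions: BnBr (4.2 equiv), K2CO3, DMF, 0 → 23 °C, argon
Reagents that add atoms: benzyl bromide, BrCc1ccccc1
Why: Williamson etherification of the four phenols under weak carbonate base, which does not ionise the secondary 3-hydroxyl and leaves the C2 and C3 centres of the chiral-pool unit untouched; argon keeps the catechol from oxidising before it is capped.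

Step 11
Reactants: 19 5,7,3',4'-tetra-O-benzyl-(−)-epicatechin, 16 3,4,5-tris(benzyloxy)benzoyl chloride
Product: 20 5,7,3',4'-tetra-O-benzyl-(−)-epicatechin 3-O-[3,4,5-tris(benzyloxy)benzoate]
Conditions: Et3N, DMAP (cat.), CH2Cl2, 0 → 23 °C
Reagents that add atoms: none
Why: DMAP-catalysed acylation of the axial 3-hydroxyl by the acid chloride, as in step 9, with retention at C3 because the C–O bond is not broken.

Step 12
Reactants: 17 (2R,3R)-5,7-bis(benzyloxy)-2-[3,4-bis(benzyloxy)phenyl]-4-(2-ethoxyethoxy)chroman-3-yl 3,4,5-tris(benzyloxy)benzoate, 20 5,7,3',4'-tetra-O-benzyl-(−)-epicatechin 3-O-[3,4,5-tris(benzyloxy)benzoate]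
Product: 21 tetradeca-O-benzyl epicatechin 3-O-gallate-(4β→8)-epicatechin 3-O-gallate
Conditions: TMSOTf (0.2 equiv), CH2Cl2, −78 → −40 °C; 20 in excess (3 equiv, recovered)
Reagents that add atoms: none
Why: Lewis-acid ionisation of the C4 ether gives the flavan-4-yl cation, which alkylates C8 of 20 in the Friedel–Crafts-type 4→8 coupling known from procyanidin synthesis; the 3-O-acyl carbonyl bridges the α-face and the cis 2-aryl group shields it too, so the nucleophile enters from the β-face (3,4-trans), while the excess of 20 suppresses self-condensation of 17.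

Step 13
Reactants: 15 (2R,3R)-5,7-bis(benzyloxy)-2-[3,4-bis(benzyloxy)phenyl]-4-(2-ethoxyethoxy)chroman-3-ol, 21 tetradeca-O-benzyl epicatechin 3-O-gallate-(4β→8)-epicatechin 3-O-gallate
Product: 22 octadeca-O-benzyl epicatechin-(4β→8)-epicatechin 3-O-gallate-(4β→8)-epicatechin 3-O-gallate
Conditions: TMSOTf (0.2 equiv), CH2Cl2, −78 → −40 °C; 15 added slowly to 21 (1.5 equiv, excess recovered)
Reagents that add atoms: none
Why: The same cation/Friedel–Crafts 4→8 coupling: the cation from 15 is attacked anti to its 3-OH and 2-aryl groups (4β) by C8 of the upper unit of 21, the most nucleophilic and least hindered free position of the dimer, and slow addition of 15 to excess 21 limits self-condensation.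

Step 14
Reactants: 22 octadeca-O-benzyl epicatechin-(4β→8)-epicatechin 3-O-gallate-(4β→8)-epicatechin 3-O-gallate
Product: 23 epicatechin-(4β→8)-epicatechin 3-O-gallate-(4β→8)-epicatechin 3-O-gallate (CNP0279403.1)
Conditions: H2 (1 atm), 20% Pd(OH)2/C, THF/MeOH/H2O, 23 °C
Reagents that add atoms: none
Why: Hydrogenolysis of the eighteen benzyl ethers over Pd(OH)2/C under neutral conditions, to which the two gallate esters, the interflavan bonds and all eight stereocentres are inert.

**Compound list**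

1 | 1,3,5-trifluorobenzene | Fc1cc(F)cc(F)c1 | starting material
2 | 1,3-bis(benzyloxy)-5-fluorobenzene | Fc1cc(OCc2ccccc2)cc(OCc2ccccc2)c1 | intermediate
3 | ethyl glycolate | CCOC(=O)CO | starting material
4 | ethyl 2-(1-ethoxyethoxy)acetate | CCOC(C)OCC(=O)OCC | intermediate
5 | 2-(1-ethoxyethoxy)-N-methoxy-N-methylacetamide | CCOC(C)OCC(=O)N(C)OC | intermediate
6 | [2,4-bis(benzyloxy)-6-fluorophenyl]lithium | [Li]c1c(F)cc(OCc2ccccc2)cc1OCc1ccccc1 | intermediate
7 | 1-[2,4-bis(benzyloxy)-6-fluorophenyl]-2-(1-ethoxyethoxy)ethan-1-one | CCOC(C)OCC(=O)c1c(F)cc(OCc2ccccc2)cc1OCc1ccccc1 | intermediate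
8 | 3,4-bis(benzyloxy)benzaldehyde | O=Cc1ccc(OCc2ccccc2)c(OCc2ccccc2)c1 | starting material
9 | lithium (Z)-enolate of 7 | [Li+].[O-]/C(=C\OC(C)OCC)c1c(F)cc(OCc2ccccc2)cc1OCc1ccccc1 | intermediate
10 | lithium aldolate (3-aryl-3-oxido-2-(1-ethoxyethoxy)-1-(2-fluoroaryl)propan-1-one) | [Li+].[O-]C(c1ccc(OCc2ccccc2)c(OCc2ccccc2)c1)C(OC(C)OCC)C(=O)c1c(F)cc(OCc2ccccc2)cc1OCc1ccccc1 | intermediate
11 | rac-5,7-bis(benzyloxy)-2-[3,4-bis(benzyloxy)phenyl]-3-(1-ethoxyethoxy)chroman-4-one | CCOC(C)OC1C(=O)c2c(OCc3ccccc3)cc(OCc3ccccc3)cc2OC1c1ccc(OCc3ccccc3)c(OCc3ccccc3)c1 | intermediate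
12 | rac-5,7-bis(benzyloxy)-2-[3,4-bis(benzyloxy)phenyl]-3-(1-ethoxyethoxy)chroman-4-ol | CCOC(C)OC1C(O)c2c(OCc3ccccc3)cc(OCc3ccccc3)cc2OC1c1ccc(OCc3ccccc3)c(OCc3ccccc3)c1 | intermediate
13 | rac-(2,3-trans)-5,7-bis(benzyloxy)-2-[3,4-bis(benzyloxy)phenyl]-4-(2-ethoxyethoxy)chroman-3-ol | OC1C(OCCOCC)c2c(OCc3ccccc3)cc(OCc3ccccc3)cc2OC1c1ccc(OCc3ccccc3)c(OCc3ccccc3)c1 | intermediate
14 | rac-5,7-bis(benzyloxy)-2-[3,4-bis(benzyloxy)phenyl]-4-(2-ethoxyethoxy)chroman-3-one | O=C1C(OCCOCC)c2c(OCc3ccccc3)cc(OCc3ccccc3)cc2OC1c1ccc(OCc3ccccc3)c(OCc3ccccc3)c1 | intermediate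
15 | (2R,3R)-5,7-bis(benzyloxy)-2-[3,4-bis(benzyloxy)phenyl]-4-(2-ethoxyethoxy)chroman-3-ol | O[C@@H]1C(OCCOCC)c2c(OCc3ccccc3)cc(OCc3ccccc3)cc2O[C@@H]1c1ccc(OCc3ccccc3)c(OCc3ccccc3)c1 | intermediate
16 | 3,4,5-tris(benzyloxy)benzoyl chloride | O=C(Cl)c1cc(OCc2ccccc2)c(OCc2ccccc2)c(OCc2ccccc2)c1 | starting material
17 | (2R,3R)-5,7-bis(benzyloxy)-2-[3,4-bis(benzyloxy)phenyl]-4-(2-ethoxyethoxy)chroman-3-yl 3,4,5-tris(benzyloxy)benzoate | O=C(O[C@@H]1C(OCCOCC)c2c(OCc3ccccc3)cc(OCc3ccccc3)cc2O[C@@H]1c1ccc(OCc3ccccc3)c(OCc3ccccc3)c1)c1cc(OCc3ccccc3)c(OCc3ccccc3)c(OCc3ccccc3)c1 | intermediate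
18 | (−)-epicatechin | O[C@@H]1Cc2c(O)cc(O)cc2O[C@@H]1c1ccc(O)c(O)c1 | starting material
19 | 5,7,3',4'-tetra-O-benzyl-(−)-epicatechin [(2R,3R)-5,7-bis(benzyloxy)-2-[3,4-bis(benzyloxy)phenyl]chroman-3-ol] | O[C@@H]1Cc2c(OCc3ccccc3)cc(OCc3ccccc3)cc2O[C@@H]1c1ccc(OCc3ccccc3)c(OCc3ccccc3)c1 | intermediate
20 | 5,7,3',4'-tetra-O-benzyl-(−)-epicatechin 3-O-[3,4,5-tris(benzyloxy)benzoate] | O=C(O[C@@H]1Cc2c(OCc3ccccc3)cc(OCc3ccccc3)cc2O[C@@H]1c1ccc(OCc3ccccc3)c(OCc3ccccc3)c1)c1cc(OCc3ccccc3)c(OCc3ccccc3)c(OCc3ccccc3)c1 | intermediate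
21 | tetradeca-O-benzyl epicatechin 3-O-gallate-(4β→8)-epicatechin 3-O-gallate | O=C(O[C@@H]1[C@@H](c2c(OCc5ccccc5)cc(OCc5ccccc5)c3c2O[C@H](c2ccc(OCc5ccccc5)c(OCc5ccccc5)c2)[C@H](OC(=O)c2cc(OCc5ccccc5)c(OCc5ccccc5)c(OCc5ccccc5)c2)C3)c2c(OCc5ccccc5)cc(OCc5ccccc5)cc2O[C@@H]1c1ccc(OCc5ccccc5)c(OCc5ccccc5)c1)c1cc(OCc5ccccc5)c(OCc5ccccc5)c(OCc5ccccc5)c1 | intermediate
22 | octadeca-O-benzyl epicatechin-(4β→8)-epicatechin 3-O-gallate-(4β→8)-epicatechin 3-O-gallate | O=C(O[C@@H]1[C@@H](c2c(OCc5ccccc5)cc(OCc5ccccc5)c3c2O[C@H](c2ccc(OCc5ccccc5)c(OCc5ccccc5)c2)[C@H](OC(=O)c2cc(OCc5ccccc5)c(OCc5ccccc5)c(OCc5ccccc5)c2)C3)c2c(OCc5ccccc5)cc(OCc5ccccc5)c([C@H]3c4c(OCc5ccccc5)cc(OCc5ccccc5)cc4O[C@H](c4ccc(OCc5ccccc5)c(OCc5ccccc5)c4)[C@@H]3O)c2O[C@@H]1c1ccc(OCc5ccccc5)c(OCc5ccccc5)c1)c1cc(OCc5ccccc5)c(OCc5ccccc5)c(OCc5ccccc5)c1 | intermediate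
23 | epicatechin-(4β→8)-epicatechin 3-O-gallate-(4β→8)-epicatechin 3-O-gallate (CNP0279403.1) | O=C(O[C@@H]1[C@@H](c2c(O)cc(O)c3c2O[C@H](c2ccc(O)c(O)c2)[C@H](OC(=O)c2cc(O)c(O)c(O)c2)C3)c2c(O)cc(O)c([C@H]3c4c(O)cc(O)cc4O[C@H](c4ccc(O)c(O)c4)[C@@H]3O)c2O[C@@H]1c1ccc(O)c(O)c1)c1cc(O)c(O)c(O)c1 | target

**Step count and risks**

Total step count: 14. Longest linear sequence: 11 steps (3 → 4 → 5 → 7 → 11 → 13 → 14 → 15 → 17 → 21 → 22 → 23).

Steps most likely to fail:

Step 5. Retro-aldol cleavage of the aldolate and base-induced E1cB ring-opening of the chromanone may outrun the SNAr closure, so that the ketone and aldehyde are returned or a chalcone accumulates. The fallback closes the ring in the classical sense through O1–C2 and sets out from 7. Fluoride is first exchanged for hydroxide with a weakly basic hydroxide surrogate ((E)-benzaldoxime, Cs2CO3, DMSO, 60 °C), which does not fully enolise the ketone. SNAr gives the O-aryl oxime 1-[2,4-bis(benzyloxy)-6-[(benzylideneamino)oxy]phenyl]-2-(1-ethoxyethoxy)ethan-1-one F1, which is not isolated. F1 loses benzonitrile under the same base to give 1-[2,4-bis(benzyloxy)-6-hydroxyphenyl]-2-(1-ethoxyethoxy)ethan-1-one F2. Claisen–Schmidt condensation of F2 with 8 (KOH, EtOH) should give (Z)-1-[2,4-bis(benzyloxy)-6-hydroxyphenyl]-3-[3,4-bis(benzyloxy)phenyl]-2-(1-ethoxyethoxy)prop-2-en-1-one F3. Oxa-Michael cyclisation of this 2'-hydroxychalcone (NaOAc, EtOH, reflux) comes back to the route at 11.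

Step 8. The extra α'-alkoxy group at C4 may erode the discrimination of the catalyst, and under base the C4 alkoxide may be lost through the C2 enolate towards an anthocyanidin-type oxidopyrylium, giving low selectivity or decomposition. The fallback removes the C4 oxygen before the stereo-defining reduction and puts it back afterwards; it sets out from 13. Ionic reduction of the C4 ether (Et3SiH, BF3·OEt2, CH2Cl2, −78 → 0 °C) should give rac-(2,3-trans)-5,7-bis(benzyloxy)-2-[3,4-bis(benzyloxy)phenyl]chroman-3-ol F4. Dess–Martin oxidation gives rac-5,7-bis(benzyloxy)-2-[3,4-bis(benzyloxy)phenyl]chroman-3-one F5, a plain α-aryl cyclic ketone. The same hydrogenation with dynamic kinetic resolution should then give 5,7,3',4'-tetra-O-benzyl-(−)-epicatechin, which is identical with compound 19 of the list. Benzylic oxidation of 19 with DDQ in the presence of 2-ethoxyethanol (CH2Cl2, 23 °C) comes back to the route at 15.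

Step 13. The cation from 15 may be captured by the free, nucleophilic A-ring of a second molecule of 15 (oligomerisation), and attack of 21 may be split between C8 and C6. The fallback caps C8 of the electrophile and sets out from 15. Bromination (NBS, CH2Cl2, −78 °C) should give (2R,3R)-5,7-bis(benzyloxy)-2-[3,4-bis(benzyloxy)phenyl]-8-bromo-4-(2-ethoxyethoxy)chroman-3-ol F6, which can no longer act as a nucleophile. TMSOTf coupling of F6 with 21 in near-equimolar amounts should give the 8-bromo octadeca-O-benzyl trimer F7. Hydrogenolysis of F7 (H2, Pd(OH)2/C, Et3N, THF/MeOH/H2O) removes bromine together with the benzyl groups and comes back to the route at 23.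

**Further compounds**

F1 | step 5 | 1-[2,4-bis(benzyloxy)-6-[(benzylideneamino)oxy]phenyl]-2-(1-ethoxyethoxy)ethan-1-one | CCOC(C)OCC(=O)c1c(O/N=C/c2ccccc2)cc(OCc2ccccc2)cc1OCc1ccccc1
F2 | step 5 | 1-[2,4-bis(benzyloxy)-6-hydroxyphenyl]-2-(1-ethoxyethoxy)ethan-1-one | CCOC(C)OCC(=O)c1c(O)cc(OCc2ccccc2)cc1OCc1ccccc1
F3 | step 5 | (Z)-1-[2,4-bis(benzyloxy)-6-hydroxyphenyl]-3-[3,4-bis(benzyloxy)phenyl]-2-(1-ethoxyethoxy)prop-2-en-1-one | CCOC(C)O/C(=C\c1ccc(OCc2ccccc2)c(OCc2ccccc2)c1)C(=O)c1c(O)cc(OCc2ccccc2)cc1OCc1ccccc1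
F4 | step 8 | rac-(2,3-trans)-5,7-bis(benzyloxy)-2-[3,4-bis(benzyloxy)phenyl]chroman-3-ol | OC1Cc2c(OCc3ccccc3)cc(OCc3ccccc3)cc2OC1c1ccc(OCc3ccccc3)c(OCc3ccccc3)c1
F5 | step 8 | rac-5,7-bis(benzyloxy)-2-[3,4-bis(benzyloxy)phenyl]chroman-3-one | O=C1Cc2c(OCc3ccccc3)cc(OCc3ccccc3)cc2OC1c1ccc(OCc3ccccc3)c(OCc3ccccc3)c1
F6 | step 13 | (2R,3R)-5,7-bis(benzyloxy)-2-[3,4-bis(benzyloxy)phenyl]-8-bromo-4-(2-ethoxyethoxy)chroman-3-ol | O[C@@H]1C(OCCOCC)c2c(OCc3ccccc3)cc(OCc3ccccc3)c(Br)c2O[C@@H]1c1ccc(OCc3ccccc3)c(OCc3ccccc3)c1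
F7 | step 13 | 8-bromo (top unit) octadeca-O-benzyl epicatechin-(4β→8)-epicatechin 3-O-gallate-(4β→8)-epicatechin 3-O-gallate | O=C(O[C@@H]1[C@@H](c2c(OCc5ccccc5)cc(OCc5ccccc5)c3c2O[C@H](c2ccc(OCc5ccccc5)c(OCc5ccccc5)c2)[C@H](OC(=O)c2cc(OCc5ccccc5)c(OCc5ccccc5)c(OCc5ccccc5)c2)C3)c2c(OCc5ccccc5)cc(OCc5ccccc5)c([C@H]3c4c(OCc5ccccc5)cc(OCc5ccccc5)c(Br)c4O[C@H](c4ccc(OCc5ccccc5)c(OCc5ccccc5)c4)[C@@H]3O)c2O[C@@H]1c1ccc(OCc5ccccc5)c(OCc5ccccc5)c1)c1cc(OCc5ccccc5)c(OCc5ccccc5)c(OCc5ccccc5)c1
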